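**Strategy.** The route rests on disconnecting the C2–C3 bond of the furan-2(5H)-one ring (lactone carbonyl carbon to the α-carbon that carries the two-carbon tether to the hydroxy-ε-ring). Because C4 bears only hydrogen and C3=C4 is endocyclic, the ring is the formal trans-adduct of a formyl C–H across an alkyne. A propargyl formate, with O1–C2 and C5 already in place, is isomerised by cationic Rh(I) to the 3-substituted butenolide in one atom-economic operation. The precursor is an acyclic 5-(cyclohexenyl)pent-2-ynyl formate. The (Z)-C5=C6 alkylidene and the polyene follow by vinylogous aldol condensation with a C25 apo-carotenal (C15 Wittig salt plus C10 dialdehyde).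

Key step: step 6

Remark (assumption): (R)-α-ionone of natural grade is taken as commercially available in enantiopure form, and a cytochrome P450 BM3 variant active on α-ionone is used as a catalyst. Butenolide atoms are numbered O1, C2 (carbonyl), C3, C4, C5; C6 is the exocyclic carbon.

**Ring A / butenolide branch**

Step 1
Reactants: 1 (R)-α-ionone
Product: 2 (3R,6R)-3-hydroxy-α-ionone
Conditions: engineered cytochrome P450 BM3 monooxygenase variant, NADPH (cat.), glucose, glucose dehydrogenase, air, phosphate buffer pH 7.5, 25 °C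
Reagents that add atoms: dioxygen, O=O
Why: Enzymatic allylic C–H hydroxylation (P450 hydrogen abstraction–oxygen rebound) of a substrate class known for such variants; the ring allylic CH2 (C3) is oxidised on the face anti to the C6 side chain, so the enzyme pocket sets the new 3R centre trans to the existing 6R centre.

Step 2
Reactants: 2 (3R,6R)-3-hydroxy-α-ionone
Product: 3 (3E)-4-[(1R,4R)-4-(tert-butyldimethylsilyloxy)-2,6,6-trimethylcyclohex-2-en-1-yl]but-3-en-2-one
Conditions: TBSCl, imidazole, DMF, rt
Reagents that add atoms: tert-butyldimethylsilyl chloride, C[Si](C)(Cl)C(C)(C)C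
Why: Standard silylation of the secondary allylic alcohol, which must be masked before the strong-base and silyl triflate steps; no stereocentre is touched.

Step 3
Reactants: 3 silyl ether of hydroxy-α-ionone
Product: 4 4-[(1R,4R)-4-(tert-butyldimethylsilyloxy)-2,6,6-trimethylcyclohex-2-en-1-yl]butan-2-one
Conditions: H2 (1–3 atm), RhCl(PPh3)3 (5 mol%), benzene–EtOH, rt
Reagents that add atoms: none
Why: Homogeneous hydrogenation with Wilkinson's catalyst is highly sensitive to alkene substitution, so the disubstituted enone C=C should be saturated while the trisubstituted ring alkene, the ketone and the silyl ether remain; the neutral conditions leave the allylic C6 centre untouched.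

Step 4
Reactants: 4 saturated methyl ketone
Product: 8 5-[(1R,4R)-4-(tert-butyldimethylsilyloxy)-2,6,6-trimethylcyclohex-2-en-1-yl]pent-2-yn-1-ol, via lithium enolate 5 (not isolated), via enol diethyl phosphate 6 (not isolated), via lithium acetylide 7 (not isolated)
Conditions: LDA (1.05 equiv), THF, −78 °C; ClP(O)(OEt)2, −78 °C → rt; LDA (2.3 equiv), −78 °C → rt; (CH2O)n, 0 °C → rt; aq NH4Cl
Reagents that add atoms: paraformaldehyde (formaldehyde), C=O
Why: Methyl ketone-to-alkyne conversion by the enol phosphate elimination protocol: kinetic deprotonation of the methyl group, O-phosphorylation, base-induced loss of phosphate to the terminal alkyne, which is deprotonated in the flask and adds as its acetylide to formaldehyde.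

Step 5
Reactants: 8 propargylic alcohol
Product: 9 5-[(1R,4R)-4-(tert-butyldimethylsilyloxy)-2,6,6-trimethylcyclohex-2-en-1-yl]pent-2-yn-1-yl formate
Conditions: HCO2H, DCC, DMAP (cat.), CH2Cl2, 0 °C
Reagents that add atoms: formic acid, O=CO
Why: Steglich esterification (carbodiimide activation, acyl transfer through DMAP) of the unhindered primary alcohol; it installs the O1–C2 bond and the future lactone carbonyl carbon, with alkyne and silyl ether inert.

Step 6
Reactants: 9 propargyl formate
Product: 10 3-{2-[(1R,4R)-4-(tert-butyldimethylsilyloxy)-2,6,6-trimethylcyclohex-2-en-1-yl]ethyl}furan-2(5H)-one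
Conditions: [Rh(dppe)]2(BF4)2 (5–10 mol%), degassed acetone, 25–40 °C, Ar
Reagents that add atoms: none
Why: Proposed new method: cationic Rh(I), held by the C3≡C4 π-bond, should insert into the formyl C–H of 9 to give an alkoxycarbonyl rhodium(III) hydride; the hydride is then delivered to C4 in a net trans-hydrometalation (a syn-adduct would place an E-alkene inside the metallacycle), giving a six-membered oxa-rhodacycle from which C–C reductive elimination forges C2–C3. The closest known reaction type is the rhodium-catalysed intramolecular trans-hydroacylation of 4-alkynals to cyclopent-2-enones, of which this is the 2-oxa (formate ester) analogue; it is new because a formate C–H, not an aldehyde C–H, must be activated. The furan-2(5H)-one ring closes in a formal 5-endo-dig mode, realised as reductive elimination from the six-membered metallacycle. No stereocentre is formed; the cis relationship of C2 and C5 across C3=C4 is dictated by the ring, and the two ring stereocentres and the silyl ether are remote and untouched. The step needs C–C closure at the distal alkyne carbon (C3) to win over decarbonylation, decarboxylative reduction of the propargylic ester and 4-exo closure; the short O–CH2 tether, the chelating diphosphine and the mild temperature are expected to secure this.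

**Ring B / polyene branch**

Step 7
Reactants: 11 (4R,6R)-4-hydroxy-2,2,6-trimethylcyclohexan-1-one (actinol)
Product: 12 (4R,6R)-4-(tert-butyldimethylsilyloxy)-2,2,6-trimethylcyclohexan-1-one
Conditions: TBSCl, imidazole, DMF, rt
Reagents that add atoms: tert-butyldimethylsilyl chloride, C[Si](C)(Cl)C(C)(C)C
Why: Standard silylation of the secondary alcohol before enolate chemistry; the carbinol centre (the future 3R centre of the β-ring) is untouched.

Step 8
Reactants: 12 silylated actinol
Product: 14 (4R)-4-(tert-butyldimethylsilyloxy)-2,6,6-trimethylcyclohex-1-en-1-yl trifluoromethanesulfonate, via lithium enolate 13 (not isolated)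
Conditions: LDA, THF, −78 °C; PhNTf2, −78 → 0 °C; aq NH4Cl
Reagents that add atoms: N-phenylbis(trifluoromethanesulfonimide), O=S(=O)(N(c1ccccc1)S(=O)(=O)C(F)(F)F)C(F)(F)F
Why: Enol triflate formation: the ketone has a single enolisable α-position, so deprotonation and O-sulfonylation give the tetrasubstituted alkenyl triflate regiospecifically; the methyl-bearing centre is erased on purpose and the silyloxy centre is not affected.

Step 9
Reactants: 14 enol triflate; 15 methyl vinyl ketone
Product: 16 (3E)-4-[(4R)-4-(tert-butyldimethylsilyloxy)-2,6,6-trimethylcyclohex-1-en-1-yl]but-3-en-2-one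
Conditions: Pd(OAc)2 (5 mol%), PPh3 (10 mol%), Et3N, DMF, 70 °C
Reagents that add atoms: none
Why: Heck reaction of an alkenyl triflate with an enone (oxidative addition, syn-carbopalladation, syn-β-hydride elimination), which gives the E-dienone.

Step 10
Reactants: 16 silyloxy-β-ionone
Product: 17 (1E)-1-[(4R)-4-(tert-butyldimethylsilyloxy)-2,6,6-trimethylcyclohex-1-en-1-yl]-3-methylpenta-1,4-dien-3-ol (both C3 epimers)
Conditions: CH2=CHMgBr, THF, −20 → 0 °C; aq NH4Cl
Reagents that add atoms: vinylmagnesium bromide, C=C[Mg]Br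
Why: Grignard 1,2-addition to the ketone of the dienone; the new tertiary carbinol centre forms as an epimer mixture, which is irrelevant because it is ionised in the next step.

Step 11
Reactants: 17 vinyl carbinol
Product: 18 {(2E,4E)-5-[(4R)-4-(tert-butyldimethylsilyloxy)-2,6,6-trimethylcyclohex-1-en-1-yl]-3-methylpenta-2,4-dien-1-yl}triphenylphosphonium bromide
Conditions: Ph3P·HBr, CH2Cl2, rt
Reagents that add atoms: triphenylphosphine hydrobromide, [Br-].[PH+](c1ccccc1)(c1ccccc1)c1ccccc1
Why: Acid-induced ionisation of the tertiary bis-allylic alcohol to a delocalised cation and capture by PPh3 at the unhindered terminus (allylic transposition, the classical C15 Wittig salt formation) should give the conjugated 2E,4E-dienyl salt; the aprotic medium should keep the silyl ether.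

Step 12
Reactants: 18 C15 phosphonium bromide; 19 (2E,4E,6E)-2,7-dimethylocta-2,4,6-trienedial (1.5–2 equiv)
Product: 22 all-E (3R)-3-(tert-butyldimethylsilyloxy)-12'-apo-β-caroten-12'-al, via phosphonium ylide 20 (not isolated), via 8Z aldehyde 21 (not isolated)
Conditions: NaOMe, CH2Cl2/MeOH, 0 °C → rt; then I2 (cat.), hexane/CH2Cl2, daylight, rt
Reagents that add atoms: none
Why: Wittig olefination of the semi-stabilised allylic ylide with one aldehyde of the excess dialdehyde (the product polyenal is less electrophilic); the new double bond forms as an E/Z mixture, and the hindered Z isomer should be funnelled to all-E by iodine-catalysed equilibration.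

**Union and completion**

Step 13
Reactants: 10 butenolide (1.2 equiv); 22 C25 aldehyde
Product: 25 bis(tert-butyldimethylsilyl) ether of the target, via 2-silyloxyfuran 23 (not isolated), via aldol silyl ether 24 (not isolated)
Conditions: TBSOTf (2.2 equiv), i-Pr2NEt (4 equiv), CH2Cl2, −78 → 0 °C; then DBU (3 equiv), 0 °C → rt, dark
Reagents that add atoms: none
Why: One-pot vinylogous Mukaiyama aldol–elimination: the 2-silyloxyfuran formed in the flask attacks the silyl-activated aldehyde through C5, and DBU-induced E1cB loss of silanolate through the 2-oxidofuran should give the thermodynamically preferred Z-alkylidene (chain cis to O1, no A(1,3) strain with C4–H); the two transient aldol stereocentres are destroyed.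

Step 14
Reactants: 25 bis-silyl ether
Product: 26 target, (3R,3'R,6'R)-3,3'-dihydroxy-7',8'-dihydro-β,ε-caroten-19',11'-olide
Conditions: HF·pyridine, pyridine, THF, 0 °C → rt, dark, Ar
Reagents that add atoms: none
Why: Fluoride-mediated cleavage of both secondary silyl ethers under buffered, non-basic conditions that should spare the enol lactone and the polyene; no stereocentre or double bond is affected.

**Compound list**

1 | (R)-α-ionone, (3E)-4-[(1R)-2,6,6-trimethylcyclohex-2-en-1-yl]but-3-en-2-one | CC1=CCCC(C)(C)[C@H]1/C=C/C(C)=O | starting material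
2 | (3R,6R)-3-hydroxy-α-ionone, (3E)-4-[(1R,4R)-4-hydroxy-2,6,6-trimethylcyclohex-2-en-1-yl]but-3-en-2-one (OH trans to side chain) | CC1=C[C@H](O)CC(C)(C)[C@H]1/C=C/C(C)=O | intermediate
3 | (3E)-4-[(1R,4R)-4-(tert-butyldimethylsilyloxy)-2,6,6-trimethylcyclohex-2-en-1-yl]but-3-en-2-one | CC1=C[C@H](O[Si](C)(C)C(C)(C)C)CC(C)(C)[C@H]1/C=C/C(C)=O | intermediate
4 | 4-[(1R,4R)-4-(tert-butyldimethylsilyloxy)-2,6,6-trimethylcyclohex-2-en-1-yl]butan-2-one | CC1=C[C@H](O[Si](C)(C)C(C)(C)C)CC(C)(C)[C@H]1CCC(C)=O | intermediate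
5 | lithium enolate of 4 (terminal, but-1-en-2-olate) | CC1=C[C@H](O[Si](C)(C)C(C)(C)C)CC(C)(C)[C@H]1CCC(=C)O[Li] | intermediate (not isolated)
6 | diethyl 4-[(1R,4R)-4-(tert-butyldimethylsilyloxy)-2,6,6-trimethylcyclohex-2-en-1-yl]but-1-en-2-yl phosphate | CC1=C[C@H](O[Si](C)(C)C(C)(C)C)CC(C)(C)[C@H]1CCC(=C)OP(=O)(OCC)OCC | intermediate (not isolated)
7 | lithium acetylide of 4-[(1R,4R)-4-(tert-butyldimethylsilyloxy)-2,6,6-trimethylcyclohex-2-en-1-yl]but-1-yne | CC1=C[C@H](O[Si](C)(C)C(C)(C)C)CC(C)(C)[C@H]1CCC#C[Li] | intermediate (not isolated)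
8 | 5-[(1R,4R)-4-(tert-butyldimethylsilyloxy)-2,6,6-trimethylcyclohex-2-en-1-yl]pent-2-yn-1-ol | CC1=C[C@H](O[Si](C)(C)C(C)(C)C)CC(C)(C)[C@H]1CCC#CCO | intermediate
9 | 5-[(1R,4R)-4-(tert-butyldimethylsilyloxy)-2,6,6-trimethylcyclohex-2-en-1-yl]pent-2-yn-1-yl formate | CC1=C[C@H](O[Si](C)(C)C(C)(C)C)CC(C)(C)[C@H]1CCC#CCOC=O | intermediate
10 | 3-{2-[(1R,4R)-4-(tert-butyldimethylsilyloxy)-2,6,6-trimethylcyclohex-2-en-1-yl]ethyl}furan-2(5H)-one | CC1=C[C@H](O[Si](C)(C)C(C)(C)C)CC(C)(C)[C@H]1CCC1=CCOC1=O | intermediate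
11 | (4R,6R)-4-hydroxy-2,2,6-trimethylcyclohexan-1-one (actinol) | O=C1[C@H](C)C[C@@H](O)CC1(C)C | starting material
12 | (4R,6R)-4-(tert-butyldimethylsilyloxy)-2,2,6-trimethylcyclohexan-1-one | O=C1[C@H](C)C[C@@H](O[Si](C)(C)C(C)(C)C)CC1(C)C | intermediate
13 | lithium (4R)-4-(tert-butyldimethylsilyloxy)-2,6,6-trimethylcyclohex-1-en-1-olate | [Li]OC1=C(C)C[C@@H](O[Si](C)(C)C(C)(C)C)CC1(C)C | intermediate (not isolated)
14 | (4R)-4-(tert-butyldimethylsilyloxy)-2,6,6-trimethylcyclohex-1-en-1-yl trifluoromethanesulfonate | O=S(=O)(OC1=C(C)C[C@@H](O[Si](C)(C)C(C)(C)C)CC1(C)C)C(F)(F)F | intermediate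
15 | methyl vinyl ketone (but-3-en-2-one) | CC(=O)C=C | starting material
16 | (3E)-4-[(4R)-4-(tert-butyldimethylsilyloxy)-2,6,6-trimethylcyclohex-1-en-1-yl]but-3-en-2-one | CC(=O)/C=C/C1=C(C)C[C@@H](O[Si](C)(C)C(C)(C)C)CC1(C)C | intermediate
17 | (1E)-1-[(4R)-4-(tert-butyldimethylsilyloxy)-2,6,6-trimethylcyclohex-1-en-1-yl]-3-methylpenta-1,4-dien-3-ol (C3 epimer mixture) | C=CC(C)(O)/C=C/C1=C(C)C[C@@H](O[Si](C)(C)C(C)(C)C)CC1(C)C | intermediate
18 | {(2E,4E)-5-[(4R)-4-(tert-butyldimethylsilyloxy)-2,6,6-trimethylcyclohex-1-en-1-yl]-3-methylpenta-2,4-dien-1-yl}triphenylphosphonium bromide | [Br-].C(/C=C(C)/C=C/C1=C(C)C[C@@H](O[Si](C)(C)C(C)(C)C)CC1(C)C)[P+](c1ccccc1)(c1ccccc1)c1ccccc1 | intermediate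
19 | (2E,4E,6E)-2,7-dimethylocta-2,4,6-trienedial | O=C/C(C)=C/C=C/C=C(C)/C=O | starting material
20 | phosphonium ylide derived from 18 | [CH-](/C=C(C)/C=C/C1=C(C)C[C@@H](O[Si](C)(C)C(C)(C)C)CC1(C)C)[P+](c1ccccc1)(c1ccccc1)c1ccccc1 | intermediate (not isolated)
21 | (2E,4E,6E,8Z,10E,12E)-13-[(4R)-4-(tert-butyldimethylsilyloxy)-2,6,6-trimethylcyclohex-1-en-1-yl]-2,7,11-trimethyltrideca-2,4,6,8,10,12-hexaenal | O=C/C(C)=C/C=C/C=C(C)/C=C\C=C(C)\C=C\C1=C(C)C[C@@H](O[Si](C)(C)C(C)(C)C)CC1(C)C | intermediate (not isolated)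
22 | (2E,4E,6E,8E,10E,12E)-13-[(4R)-4-(tert-butyldimethylsilyloxy)-2,6,6-trimethylcyclohex-1-en-1-yl]-2,7,11-trimethyltrideca-2,4,6,8,10,12-hexaenal | O=C/C(C)=C/C=C/C=C(C)/C=C/C=C(C)/C=C/C1=C(C)C[C@@H](O[Si](C)(C)C(C)(C)C)CC1(C)C | intermediate
23 | 2-(tert-butyldimethylsilyloxy)-3-{2-[(1R,4R)-4-(tert-butyldimethylsilyloxy)-2,6,6-trimethylcyclohex-2-en-1-yl]ethyl}furan | CC1=C[C@H](O[Si](C)(C)C(C)(C)C)CC(C)(C)[C@H]1CCc1ccoc1O[Si](C)(C)C(C)(C)C | intermediate (not isolated)
24 | aldol silyl ether: butenolide 10 bonded at C5 to the former aldehyde carbon of 22, which carries OTBS (diastereomer mixture at these two centres) | CC1=C[C@H](O[Si](C)(C)C(C)(C)C)CC(C)(C)[C@H]1CCC1=CC(OC1=O)C(O[Si](C)(C)C(C)(C)C)/C(C)=C/C=C/C=C(C)/C=C/C=C(C)/C=C/C1=C(C)C[C@@H](O[Si](C)(C)C(C)(C)C)CC1(C)C | intermediate (not isolated)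
25 | bis(tert-butyldimethylsilyl) ether of the target (5Z, all-E chain) | CC1=C[C@H](O[Si](C)(C)C(C)(C)C)CC(C)(C)[C@H]1CCC1=C/C(=C/C(C)=C/C=C/C=C(C)/C=C/C=C(C)/C=C/C2=C(C)C[C@@H](O[Si](C)(C)C(C)(C)C)CC2(C)C)OC1=O | intermediate
26 | (5Z)-3-{2-[(1R,4R)-4-hydroxy-2,6,6-trimethylcyclohex-2-en-1-yl]ethyl}-5-{(2E,4E,6E,8E,10E,12E)-13-[(4R)-4-hydroxy-2,6,6-trimethylcyclohex-1-en-1-yl]-2,7,11-trimethyltrideca-2,4,6,8,10,12-hexaen-1-ylidene}furan-2(5H)-one | CC1=C[C@H](O)CC(C)(C)[C@H]1CCC1=C/C(=C/C(C)=C/C=C/C=C(C)/C=C/C=C(C)/C=C/C2=C(C)C[C@@H](O)CC2(C)C)OC1=O | target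

**Summary**

Total step count: 14.
Longest linear sequence: 8 steps (steps 1–6, 13, 14; the branch through steps 7–12, 13, 14 is equally long).

Steps most likely to fail:

1. Step 6 (the step proposed as a new method). The formate C–H activation may be outrun by decarbonylation to the alcohol or by ionisation of the propargylic C–O bond followed by decarboxylative hydride transfer, so that the formate is lost before C–C closure. The fallback uses known chemistry and forms the same C2–C3 bond. Setting out from 8, trans-hydroalumination with Red-Al (THF, 0 °C) and iodinolysis (I2, −78 °C) would give the (2Z)-3-iodoallylic alcohol F1. Phenyl chloroformate and pyridine would convert it into the phenyl carbonate F2. Iodine–lithium exchange (t-BuLi, 2.1 equiv, THF–Et2O, −100 °C) would generate the vinyllithium F3, which closes the ring by Parham cyclisation onto the carbonate carbonyl with loss of phenoxide. The route is rejoined at 10.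

2. Step 1. Conversion may stall on preparative scale, or over-oxidation to the 3-ketone and erosion of face selectivity may occur. The fallback is chemical. Setting out from 1, ketalisation (ethylene glycol, PPTS, benzene, reflux) would give the dioxolane F4. Allylic oxidation (t-BuOOH, cat. Rh2(cap)4, CH2Cl2) would give the ring enone F5. CBS reduction ((S)-Me-CBS, catecholborane, toluene, −78 °C; alkenyl arm as the large group) would give the 3R allylic alcohol F6, and silylation (TBSCl, imidazole) the silyl ether F7. Mild hydrolysis of the dioxolane (PPTS, acetone–water) rejoins the route at 3.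

3. Step 13. Silyl triflate activation may isomerise or degrade the long polyenal, and the elimination may stop at the aldol stage or give poor Z selectivity. The fallback reverses the order of the last two C–C bond formations. Setting out from 10 and excess dialdehyde 19, the silyloxyfuran 23 would add to one aldehyde of this robust trienedial to give the aldol silyl ether F8 (not isolated). DBU elimination would give the butenolide trienal F9. Wittig olefination of F9 with ylide 20 (from 18, NaHMDS, THF, −78 °C) would then build the polyene last. The isomer that is Z at the new double bond, F10, would be equilibrated with catalytic iodine, and the route is rejoined at 25.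

Further compounds
F1 | step 6 | (2Z)-3-iodo-5-[(1R,4R)-4-(tert-butyldimethylsilyloxy)-2,6,6-trimethylcyclohex-2-en-1-yl]pent-2-en-1-ol | CC1=C[C@H](O[Si](C)(C)C(C)(C)C)CC(C)(C)[C@H]1CC/C(I)=C/CO
F2 | step 6 | phenyl carbonate of F1 | CC1=C[C@H](O[Si](C)(C)C(C)(C)C)CC(C)(C)[C@H]1CC/C(I)=C/COC(=O)Oc1ccccc1
F3 | step 6 | vinyllithium from F2 (Li in place of I, not isolated) | CC1=C[C@H](O[Si](C)(C)C(C)(C)C)CC(C)(C)[C@H]1CC/C([Li])=C/COC(=O)Oc1ccccc1
F4 | step 1 | (6R)-α-ionone ethylene ketal, 2-methyl-2-{(1E)-2-[(1R)-2,6,6-trimethylcyclohex-2-en-1-yl]ethenyl}-1,3-dioxolane | CC1=CCCC(C)(C)[C@H]1/C=C/C1(C)OCCO1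
F5 | step 1 | (6R)-3-oxo-α-ionone ethylene ketal | CC1=CC(=O)CC(C)(C)[C@H]1/C=C/C1(C)OCCO1
F6 | step 1 | (3R,6R)-3-hydroxy-α-ionone ethylene ketal | CC1=C[C@H](O)CC(C)(C)[C@H]1/C=C/C1(C)OCCO1
F7 | step 1 | tert-butyldimethylsilyl ether of F6 | CC1=C[C@H](O[Si](C)(C)C(C)(C)C)CC(C)(C)[C@H]1/C=C/C1(C)OCCO1
F8 | step 13 | aldol silyl ether of 23 with one aldehyde of 19 (diastereomer mixture, not isolated) | CC1=C[C@H](O[Si](C)(C)C(C)(C)C)CC(C)(C)[C@H]1CCC1=CC(OC1=O)C(O[Si](C)(C)C(C)(C)C)/C(C)=C/C=C/C=C(C)/C=O
F9 | step 13 | (2E,4E,6E)-2,7-dimethyl-8-[(2Z)-furan-2(5H)-on-5-ylidene]octa-2,4,6-trienal carrying the silylated ring A ethyl group at C3 of the furanone | CC1=C[C@H](O[Si](C)(C)C(C)(C)C)CC(C)(C)[C@H]1CCC1=C/C(=C/C(C)=C/C=C/C=C(C)/C=O)OC1=O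
F10 | step 13 | isomer of 25 that is Z at the double bond formed in the Wittig reaction | CC1=C[C@H](O[Si](C)(C)C(C)(C)C)CC(C)(C)[C@H]1CCC1=C/C(=C/C(C)=C/C=C/C=C(C)/C=C\C=C(C)\C=C\C2=C(C)C[C@@H](O[Si](C)(C)C(C)(C)C)CC2(C)C)OC1=O
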